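**Plan**

1. Target: methyl 8β-acetoxy-3β-angeloyloxy-5α-hydroxyeudesma-4(15),11(13)-dien-12-oate (3S,5S,7R,8R,10R); eudesmane numbering C1–C15 is used for every intermediate.
2. Retrosynthetic cuts: the two ester C–O bonds; C7–C8 of ring B (indium allylation); C7–C11 (Baylis–Hillman) and C8–C9 (Wittig); C4–C15 (Mannich); C2–O (SmI2); last, C5–C10 and C1–C2 of ring A by [4+2] addition of a 3-silyloxyfuran to methacrolein.
3. Enabling feature: in ring A the carbinol carbon C5 and the quaternary C10 are adjacent, the C5 oxygen and the C10 methyl are trans, and C5 is 1,4 to C2. Ring A can therefore be built as a 7-oxanorbornene whose bridge oxygen (C2–O–C5) is the furan oxygen and is later cut only at C2, next to a C3 ketone.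
4. Forward order: furan → oxygen-bridged ring A → C15 added through the silyl enol ether left by the cycloaddition, bridge opened, C3 alcohol set → chains on C10 and C5 extended → ring B closed last between C7 and C8.
5. Stereochemistry: C10 and C5 from the catalyst-controlled exo cycloaddition; C3 from axial hydride delivery; C7 and C8 from a chair Zimmerman–Traxler closure on the trans-decalin being formed.

Key step: step 6

Assumption: the (S)-oxazaborolidinium ion is taken to expose the Re face of the methacrolein α-carbon (formyl C–H···O model for 2-substituted acroleins); enol ethers 12–17 (E/Z) and acetals 18–27 (C8 anomers) are carried as mixtures that converge later.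

**Route**

Step 1
Reactants: 1 but-3-yn-1-ol
Product: 2 tert-butyl(but-3-yn-1-yloxy)diphenylsilane
Conditions: TBDPSCl, imidazole, CH2Cl2, 0 °C → rt
Reagents that add atoms: tert-butyl(chloro)diphenylsilane, CC(C)(C)[Si](Cl)(c1ccccc1)c1ccccc1
Why: Silylation of a primary alcohol is routine, and the TBDPS ether should outlast the later acidic removal of a TBS group.

Step 2
Reactants: 2 tert-butyl(but-3-yn-1-yloxy)diphenylsilane; 3 (tert-butyldimethylsilyloxy)acetaldehyde
Product: 5 rac-1-(tert-butyldimethylsilyloxy)-6-(tert-butyldiphenylsilyloxy)hex-3-yn-2-ol, via lithium acetylide 4 (not isolated)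
Conditions: n-BuLi, THF, −78 °C; then 3, −78 → −20 °C; H2O
Reagents that add atoms: none
Why: Addition of a lithium acetylide to an aldehyde (alkynylation) is reliable; the racemic carbinol centre is oxidised away in step 3.

Step 3
Reactants: 5 rac-1-(tert-butyldimethylsilyloxy)-6-(tert-butyldiphenylsilyloxy)hex-3-yn-2-ol
Product: 6 1-(tert-butyldimethylsilyloxy)-6-(tert-butyldiphenylsilyloxy)hex-3-yn-2-one
Conditions: Dess–Martin periodinane, CH2Cl2, 0 °C → rt
Reagents that add atoms: none
Why: Dess–Martin oxidation converts propargylic alcohols into ynones under neutral conditions that leave both silyl ethers intact.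

Step 4
Reactants: 6 1-(tert-butyldimethylsilyloxy)-6-(tert-butyldiphenylsilyloxy)hex-3-yn-2-one
Product: 8 5-[2-(tert-butyldiphenylsilyloxy)ethyl]furan-3(2H)-one, via diethylamino enone 7 (not isolated)
Conditions: Et2NH, EtOH, 0 °C → rt; then AcOH/THF/H2O 3:1:1, rt
Reagents that add atoms: none
Why: Conjugate addition of a secondary amine to the ynone, then acid-promoted addition–elimination by the α′-hydroxyl (freed from its TBS ether by the same aqueous acetic acid, which spares the TBDPS ether), is the classical 3(2H)-furanone synthesis from α′-hydroxy ynones.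

Step 5
Reactants: 8 5-[2-(tert-butyldiphenylsilyloxy)ethyl]furan-3(2H)-one
Product: 9 4-(tert-butyldimethylsilyloxy)-2-[2-(tert-butyldiphenylsilyloxy)ethyl]furan
Conditions: TBSOTf, Et3N, CH2Cl2, −78 → 0 °C
Reagents that add atoms: tert-butyldimethylsilyl trifluoromethanesulfonate, CC(C)(C)[Si](C)(C)OS(=O)(=O)C(F)(F)F
Why: Silyl enol ether formation at the C2 methylene of the furanone is driven by aromatisation and gives the 3-silyloxyfuran.

Step 6
Reactants: 9 4-(tert-butyldimethylsilyloxy)-2-[2-(tert-butyldiphenylsilyloxy)ethyl]furan; 10 methacrolein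
Product: 11 (1R,4R,5S)-2-(tert-butyldimethylsilyloxy)-4-[2-(tert-butyldiphenylsilyloxy)ethyl]-5-methyl-7-oxabicyclo[2.2.1]hept-2-ene-5-carbaldehyde (formyl exo; ring A with oxygen bridging C2 and C5)
Conditions: (S)-3,3-diphenyl-1-(2-methylphenyl)tetrahydro-1H,3H-pyrrolo[1,2-c][1,3,2]oxazaborole (20 mol %), HN(SO2CF3)2 (18 mol %), CH2Cl2, −78 °C
Reagents that add atoms: none
Why: Proposed new method: the oxazaborolidinium ion binds methacrolein at the formyl oxygen (s-trans enal, formyl C–H···O contact, one face covered by the neighbouring phenyl group); furan carbon C2, the most nucleophilic one (next to the silyloxy carbon and the ring oxygen), attacks the CH2 terminus, and the boron enolate then closes from C10 onto the 2H-furanium carbon C5 on the same furan face, a strongly asynchronous [4+2] addition. The closest known reaction types are oxazaborolidinium-catalysed Diels–Alder reactions of 2-substituted acroleins with cyclopentadiene and of furan with acrylates, and thermal or Lewis-acid cycloadditions of 3-alkoxy- and 3-silyloxyfurans; their combination on a 2-alkyl-4-silyloxyfuran, joining two fully substituted carbons, has not been shown. Ring A closes as the six-membered ring of the [4+2] mode (in the stepwise limit a six-membered enolate-to-oxocarbenium closure) and gives the 7-oxabicyclo[2.2.1]heptene. C10 is set by the catalyst, which leaves the Re face of the α-carbon open to C5; C5 and C2 are tied to each other by suprafacial addition across the furan and to C10 by the exo position of the formyl group (α-methyl endo), which puts C9 syn to the oxygen bridge and so the C10 methyl anti to the C5 oxygen. The step needs regioselectivity (C2 to C1, secured by the silyloxy group), exo selectivity (usual for 2-substituted acroleins), face selectivity (catalyst) and ring closure in preference to proton or silyl transfer to an open conjugate adduct, so it is run and quenched at −78 °C before the adduct can revert.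

Step 7
Reactants: 11 exo-formyl 7-oxanorbornene adduct
Product: 12 enol ether: 11 with the exo-formyl group converted into exo-CH=CH–OMe (C9=C8, E/Z mixture)
Conditions: MeOCH2PPh3Cl, KN(SiMe3)2, THF, 0 °C; then 11, −78 → 0 °C
Reagents that add atoms: (methoxymethyl)triphenylphosphonium chloride, COC[P+](c1ccccc1)(c1ccccc1)c1ccccc1.[Cl-]
Why: Wittig methoxymethylenation works on hindered non-enolisable aldehydes and adds C8 as a masked aldehyde before any ketone is present; the alkene geometry is immaterial.

Step 8
Reactants: 12 enol ether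
Product: 13 Mannich ketone: oxygen-bridged ring A with C3 ketone, exo (α) CH2NMe2 on C4, CH2CH2OTBDPS on bridgehead C5, endo methyl and exo CH=CHOMe on C10
Conditions: CH2=NMe2+ I− (Eschenmoser's salt), CH2Cl2, 0 °C → rt; aq. NaHCO3
Reagents that add atoms: N,N-dimethylmethylideneammonium iodide, C=[N+](C)C.[I-]
Why: The Mannich reaction of a silyl enol ether with Eschenmoser's salt is regiospecific, so C15 goes onto C4 (exo face) and the C3 ketone is unveiled; the strained silyl enol ether should be far more nucleophilic than the methyl enol ether, whose β-carbon is neopentyl.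

Step 9
Reactants: 13 Mannich ketone
Product: 14 β-hydroxy ketone: cyclohexanone ring A with C3 ketone, 4α-CH2NMe2, 5α-OH, CH2CH2OTBDPS on C5, 10β-methyl, CH=CHOMe on C10
Conditions: SmI2, THF/MeOH 10:1, −78 °C
Reagents that add atoms: none
Why: Reductive cleavage of an α-alkoxy ketone by SmI2 (ketyl, loss of the α-oxygen, protonation of the samarium enolate) is established for 7-oxabicyclo[2.2.1]heptan-2-ones and cuts only C2–O, so the bridge oxygen stays on C5 as the tertiary alcohol.

Step 10
Reactants: 14 β-hydroxy ketone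
Product: 16 enone: ring A with C3 ketone, C4=CH2 (C15), 5α-OH, via trimethylammonium iodide 15 (not isolated)
Conditions: MeI, THF, rt; then CH2Cl2/sat. aq. NaHCO3, rt
Reagents that add atoms: none
Why: Quaternisation and E1cB elimination of the Mannich base (α-methylenation of a ketone) should give the α-methylene ketone, because trimethylamine is a far better leaving group than the C5 hydroxyl.

Step 11
Reactants: 16 enone
Product: 17 diol: 3β,5α-dihydroxy-4-methylene ring A (3S), other groups as in 16
Conditions: NaBH4, CeCl3·7H2O, MeOH, −78 °C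
Reagents that add atoms: none
Why: Luche reduction reduces the enone 1,2, and hydride should enter axially on the α face (where the C5 hydroxyl can also deliver it), giving the equatorial 3β-alcohol trans to the C5 hydroxyl.

Step 12
Reactants: 17 diol
Product: 18 cyclic acetal: cis-fused 2-methoxytetrahydrofuran O(C5)–C8(OMe)–C9–C10 on ring A, free 3β-OH, C4=CH2, CH2CH2OTBDPS on C5 (C8 anomers)
Conditions: pyridinium p-toluenesulfonate (10 mol %), CH2Cl2, 0 °C → rt
Reagents that add atoms: none
Why: Acid-catalysed intramolecular addition of the C5 hydroxyl to the enol ether (acetalisation, five-membered ring) masks the tertiary alcohol and the C8 aldehyde in one group that tolerates base, fluoride and oxidants.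

Step 13
Reactants: 18 cyclic acetal; 19 angelic acid
Product: 21 angelate: 18 with 3β-O-angeloyl, via mixed anhydride 20 (not isolated)
Conditions: 19, 2,4,6-trichlorobenzoyl chloride, Et3N, toluene, rt; then 18, 80 °C
Reagents that add atoms: none
Why: Yamaguchi esterification through the mixed anhydride without DMAP is the standard way to make angelates without Z→E isomerisation, and the secondary C3 hydroxyl is the only free one.

Step 14
Reactants: 21 angelate
Product: 22 primary alcohol: 21 with CH2CH2OH (C6–C7) on C5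
Conditions: Bu4NF, AcOH, THF, 0 °C → rt
Reagents that add atoms: none
Why: Buffered fluoride cleavage of the primary TBDPS ether should leave the angelate and the acetal untouched.

Step 15
Reactants: 22 primary alcohol
Product: 23 aldehyde: 22 with CH2CHO (C7 aldehyde) on C5
Conditions: Dess–Martin periodinane, pyridine, CH2Cl2, 0 °C
Reagents that add atoms: none
Why: Pyridine-buffered Dess–Martin oxidation avoids acid-induced transacetalisation, and with the C5 oxygen held in the acetal no free β-hydroxy aldehyde is formed.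

Step 16
Reactants: 23 aldehyde; 24 methyl acrylate
Product: 25 Baylis–Hillman adduct: C7 carbinol bearing C11(=CH2)CO2Me (C7 epimers)
Conditions: 24 (5 equiv), 1,4-diazabicyclo[2.2.2]octane (1 equiv), 1,4-dioxane/H2O 1:1, rt
Reagents that add atoms: none
Why: The Morita–Baylis–Hillman reaction of an aliphatic aldehyde with methyl acrylate attaches C11–C13 to C7; the new carbinol centre disappears in step 17.

Step 17
Reactants: 25 Baylis–Hillman adduct
Product: 26 allylic bromide: methyl (Z)-2-(bromomethyl)alk-2-enoate unit C7H=C11(CO2Me)CH2Br on C6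
Conditions: NBS, Me2S, CH2Cl2, 0 °C → rt
Reagents that add atoms: N-bromosuccinimide, O=C1CCC(=O)N1Br
Why: Activation of a Baylis–Hillman alcohol as its alkoxysulfonium salt and SN2′ attack of bromide gives the rearranged (Z)-bromide under neutral conditions that spare the acetal.

Step 18
Reactants: 26 allylic bromide
Product: 28 methyl 3β-angeloyloxy-5α,8β-dihydroxyeudesma-4(15),11(13)-dien-12-oate, via lactol 27 (not isolated)
Conditions: Dowex 50WX8 (H+ form), THF/H2O 4:1, rt; filter; In powder, THF/H2O 1:1, rt
Reagents that add atoms: water, O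
Why: Hydrolysis of the 2-methoxytetrahydrofuran gives a lactol whose open hydroxy aldehyde should undergo the intramolecular indium Barbier allylation known for ω-formyl 2-(bromomethyl)alk-2-enoates; the (Z)-allylindium reacts through a chair Zimmerman–Traxler transition state on the forming trans-decalin chair, which puts the acrylate equatorial on C7 (7R) and the oxygen axial on C8 (8R), cis to each other.

Step 19
Reactants: 28 methyl 3β-angeloyloxy-5α,8β-dihydroxyeudesma-4(15),11(13)-dien-12-oate
Product: 29 methyl 8β-acetoxy-3β-angeloyloxy-5α-hydroxyeudesma-4(15),11(13)-dien-12-oate (CNP0179024.1)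
Conditions: Ac2O, 4-(dimethylamino)pyridine (10 mol %), pyridine, CH2Cl2, 0 °C → rt
Reagents that add atoms: acetic anhydride, CC(=O)OC(C)=O
Why: DMAP-catalysed acetylation should esterify the secondary C8 alcohol, while the tertiary C5 alcohol does not react under these conditions.

**Compound list**

1 | but-3-yn-1-ol | C#CCCO | starting material
2 | tert-butyl(but-3-yn-1-yloxy)diphenylsilane | C#CCCO[Si](c1ccccc1)(c1ccccc1)C(C)(C)C | intermediate
3 | (tert-butyldimethylsilyloxy)acetaldehyde | O=CCO[Si](C)(C)C(C)(C)C | starting material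
4 | lithium acetylide of 2 | [Li]C#CCCO[Si](c1ccccc1)(c1ccccc1)C(C)(C)C | intermediate (not isolated)
5 | rac-1-(tert-butyldimethylsilyloxy)-6-(tert-butyldiphenylsilyloxy)hex-3-yn-2-ol (racemic, centre not specified) | CC(C)(C)[Si](C)(C)OCC(O)C#CCCO[Si](c1ccccc1)(c1ccccc1)C(C)(C)C | intermediate
6 | 1-(tert-butyldimethylsilyloxy)-6-(tert-butyldiphenylsilyloxy)hex-3-yn-2-one | CC(C)(C)[Si](C)(C)OCC(=O)C#CCCO[Si](c1ccccc1)(c1ccccc1)C(C)(C)C | intermediate
7 | (E)-4-(diethylamino)-1-(tert-butyldimethylsilyloxy)-6-(tert-butyldiphenylsilyloxy)hex-3-en-2-one | CCN(CC)/C(CCO[Si](c1ccccc1)(c1ccccc1)C(C)(C)C)=C/C(=O)CO[Si](C)(C)C(C)(C)C | intermediate (not isolated)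
8 | 5-[2-(tert-butyldiphenylsilyloxy)ethyl]furan-3(2H)-one | O=C1COC(CCO[Si](c2ccccc2)(c2ccccc2)C(C)(C)C)=C1 | intermediate
9 | 4-(tert-butyldimethylsilyloxy)-2-[2-(tert-butyldiphenylsilyloxy)ethyl]furan | CC(C)(C)[Si](C)(C)Oc1coc(CCO[Si](c2ccccc2)(c2ccccc2)C(C)(C)C)c1 | intermediate (key-step precursor)
10 | methacrolein | CC(=C)C=O | starting material
11 | (1R,4R,5S)-2-(tert-butyldimethylsilyloxy)-4-[2-(tert-butyldiphenylsilyloxy)ethyl]-5-methyl-7-oxabicyclo[2.2.1]hept-2-ene-5-carbaldehyde, formyl exo | O=C[C@@]1(C)C[C@H]2O[C@]1(CCO[Si](c3ccccc3)(c3ccccc3)C(C)(C)C)C=C2O[Si](C)(C)C(C)(C)C | intermediate (key-step product)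
12 | enol ether: 11 with exo-CH=CH–OMe in place of CHO (E/Z mixture, E written) | CO/C=C/[C@@]1(C)C[C@H]2O[C@]1(CCO[Si](c3ccccc3)(c3ccccc3)C(C)(C)C)C=C2O[Si](C)(C)C(C)(C)C | intermediate
13 | Mannich ketone: 7-oxabicyclo[2.2.1]heptan-2-one with exo-CH2NMe2 on C4 (E written) | CO/C=C/[C@@]1(C)C[C@H]2O[C@]1(CCO[Si](c3ccccc3)(c3ccccc3)C(C)(C)C)[C@H](CN(C)C)C2=O | intermediate
14 | β-hydroxy ketone: ring A, C3 ketone, 4α-CH2NMe2, 5α-OH, 10β-CH3 (E written) | CO/C=C/[C@@]1(C)CCC(=O)[C@@H](CN(C)C)[C@]1(O)CCO[Si](c2ccccc2)(c2ccccc2)C(C)(C)C | intermediate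
15 | trimethylammonium iodide of 14 | CO/C=C/[C@@]1(C)CCC(=O)[C@@H](C[N+](C)(C)C)[C@]1(O)CCO[Si](c2ccccc2)(c2ccccc2)C(C)(C)C.[I-] | intermediate (not isolated)
16 | enone: ring A, C3 ketone, C4=CH2, 5α-OH (E written) | CO/C=C/[C@@]1(C)CCC(=O)C(=C)[C@]1(O)CCO[Si](c2ccccc2)(c2ccccc2)C(C)(C)C | intermediate
17 | diol: 3β,5α-dihydroxy-4-methylene ring A (E written) | CO/C=C/[C@@]1(C)CC[C@H](O)C(=C)[C@]1(O)CCO[Si](c2ccccc2)(c2ccccc2)C(C)(C)C | intermediate
18 | cyclic acetal: cis-fused 2-methoxytetrahydrofuran (O on C5, C8 anomers not specified), 3β-OH | COC1C[C@@]2(C)CC[C@H](O)C(=C)[C@@]2(CCO[Si](c3ccccc3)(c3ccccc3)C(C)(C)C)O1 | intermediate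
19 | angelic acid, (Z)-2-methylbut-2-enoic acid | C/C=C(/C)C(=O)O | starting material
20 | angelic 2,4,6-trichlorobenzoic anhydride | C/C=C(/C)C(=O)OC(=O)c1c(Cl)cc(Cl)cc1Cl | intermediate (not isolated)
21 | angelate: 18 with 3β-O-angeloyl | COC1C[C@@]2(C)CC[C@H](OC(=O)/C(C)=C\C)C(=C)[C@@]2(CCO[Si](c3ccccc3)(c3ccccc3)C(C)(C)C)O1 | intermediate
22 | primary alcohol (C7–OH) | COC1C[C@@]2(C)CC[C@H](OC(=O)/C(C)=C\C)C(=C)[C@@]2(CCO)O1 | intermediate
23 | aldehyde (C7) | COC1C[C@@]2(C)CC[C@H](OC(=O)/C(C)=C\C)C(=C)[C@@]2(CC=O)O1 | intermediate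
24 | methyl acrylate | C=CC(=O)OC | starting material
25 | Baylis–Hillman adduct (C7 epimers not specified) | COC1C[C@@]2(C)CC[C@H](OC(=O)/C(C)=C\C)C(=C)[C@@]2(CC(O)C(=C)C(=O)OC)O1 | intermediate
26 | (Z)-allylic bromide | COC1C[C@@]2(C)CC[C@H](OC(=O)/C(C)=C\C)C(=C)[C@@]2(C/C=C(\CBr)C(=O)OC)O1 | intermediate
27 | lactol (C8 anomers, in equilibrium with the 5-hydroxy C8 aldehyde) | OC1C[C@@]2(C)CC[C@H](OC(=O)/C(C)=C\C)C(=C)[C@@]2(C/C=C(\CBr)C(=O)OC)O1 | intermediate (not isolated)
28 | methyl (3S,5S,7R,8R,10R)-3-angeloyloxy-5,8-dihydroxyeudesma-4(15),11(13)-dien-12-oate | C=C(C(=O)OC)[C@H]1C[C@@]2(O)C(=C)[C@@H](OC(=O)/C(C)=C\C)CC[C@]2(C)C[C@H]1O | intermediate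
29 | methyl (3S,5S,7R,8R,10R)-8-acetoxy-3-angeloyloxy-5-hydroxyeudesma-4(15),11(13)-dien-12-oate | C=C(C(=O)OC)[C@H]1C[C@@]2(O)C(=C)[C@@H](OC(=O)/C(C)=C\C)CC[C@]2(C)C[C@H]1OC(C)=O | target

**Count**

Total steps: 19. Longest linear sequence: 19 steps (1 → 29); 3, 10, 19 and 24 enter as purchased materials.

**Steps most likely to fail**

Step 6. The zwitterion may collapse by proton or silyl transfer to an open conjugate-addition product, the adduct may revert on warming, or exo and face selectivity may be low. Fallback (sets out from 9 and 10, returns at 13): the cycloaddition is run without the chiral catalyst, with Me2AlCl in CH2Cl2 at −78 °C, to give the racemic exo adduct F1. Wittig methoxymethylenation as in step 7 gives the racemic enol ether F2, and the Eschenmoser reaction as in step 8 gives the racemic Mannich ketone F3. This tertiary amine is resolved by crystallisation with O,O′-di-p-toluoyltartaric acid (whichever enantiomer brings 13 out of solution) as the hydrogen tartrate salt F4 of the wanted enantiomer, and aqueous NaHCO3 liberates 13.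

Step 18. The allylindium may be protonated before ring closure, the cis hydroxy ester may lactonise onto C12, or closure through the E-configured allylindium may give the C8 epimer.

Step 16. Addition to the β-branched aldehyde may be slow, leaving time for base-induced β-elimination that opens the acetal ring. Fallback (sets out from 23, returns at 25): aldol addition of the lithium enolate of methyl 3-(dimethylamino)propanoate (LiN(i-Pr)2, THF, −78 °C) to 23 gives the β-hydroxy α-(dimethylaminomethyl) ester F5. MeI converts it into the methiodide F6, and 1,8-diazabicyclo[5.4.0]undec-7-ene eliminates trimethylamine to give 25.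

**Further compounds**

F1 | step 6 | racemic exo adduct (11 and its enantiomer) | O=C[C@@]1(C)C[C@H]2O[C@]1(CCO[Si](c3ccccc3)(c3ccccc3)C(C)(C)C)C=C2O[Si](C)(C)C(C)(C)C.O=C[C@]1(C)C[C@@H]2O[C@@]1(CCO[Si](c3ccccc3)(c3ccccc3)C(C)(C)C)C=C2O[Si](C)(C)C(C)(C)C
F2 | step 6 | racemic enol ether (12 and its enantiomer) | CO/C=C/[C@@]1(C)C[C@H]2O[C@]1(CCO[Si](c3ccccc3)(c3ccccc3)C(C)(C)C)C=C2O[Si](C)(C)C(C)(C)C.CO/C=C/[C@]1(C)C[C@@H]2O[C@@]1(CCO[Si](c3ccccc3)(c3ccccc3)C(C)(C)C)C=C2O[Si](C)(C)C(C)(C)C
F3 | step 6 | racemic Mannich ketone (13 and its enantiomer) | CO/C=C/[C@@]1(C)C[C@H]2O[C@]1(CCO[Si](c3ccccc3)(c3ccccc3)C(C)(C)C)[C@H](CN(C)C)C2=O.CO/C=C/[C@]1(C)C[C@@H]2O[C@@]1(CCO[Si](c3ccccc3)(c3ccccc3)C(C)(C)C)[C@@H](CN(C)C)C2=O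
F4 | step 6 | hydrogen di-O-p-toluoyltartrate salt of 13 (hand of the tartrate not drawn) | CO/C=C/[C@@]1(C)C[C@H]2O[C@]1(CCO[Si](c3ccccc3)(c3ccccc3)C(C)(C)C)[C@H](C[NH+](C)C)C2=O.[O-]C(=O)C(OC(=O)c1ccc(C)cc1)C(OC(=O)c1ccc(C)cc1)C(=O)O
F5 | step 16 | aldol adduct of 23 with methyl 3-(dimethylamino)propanoate (epimer mixture) | COC1C[C@@]2(C)CC[C@H](OC(=O)/C(C)=C\C)C(=C)[C@@]2(CC(O)C(CN(C)C)C(=O)OC)O1
F6 | step 16 | methiodide of F5 | COC1C[C@@]2(C)CC[C@H](OC(=O)/C(C)=C\C)C(=C)[C@@]2(CC(O)C(C[N+](C)(C)C)C(=O)OC)O1.[I-]
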